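**Plan**
- Retrosynthesis: the three MOM ethers come off last. Ring C is then cut at C4–C4a and at O1–C8a in one operation, giving ring A as 3,5-bis(methoxymethoxy)benzyne and the ring B/D part as an (S)-β-silyloxy N-methoxy-N-methylamide. The amide is cut at C3–C2 (acetamide aldol) to the ring B/D aldehyde, and that at the prenyl–aryl bond and at pyran ring D.
- Forward: ring D is annulated onto 5-bromo-2,4-dihydroxybenzaldehyde (ring B), the prenyl group is coupled in, the C2–C3–C4 chain is attached and C2 is set. Ring A arrives as an aryne and ring C closes last through C4–C4a.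
- Enabling feature: ring A carries oxygen on C5, C7 and C8a. The C5 oxygen polarises the aryne C4a≡C8a, so the C2 alkoxide bonds to C8a and leaves the carbanion on C4a, six atoms from the amide carbon C4.
- Stereochemistry: C2 (S) is set by Noyori-type asymmetric transfer hydrogenation of the β-keto amide with the (S,S)-TsDPEN ruthenium catalyst. The C2–O bond is never broken afterwards, and the flavanone carbonyl is unveiled only on a mildly acidic quench.

Key step: step 11

Assumption: the given SMILES encodes the (2S)-flavanone; compounds 1, 8, 9, 13 and 15 are taken as purchasable.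

**Route**

Step 1
Reactants: 1 phloroglucinol
Product: 2 3,5-bis(methoxymethoxy)phenol
Conditions: MOMCl (2.0 equiv), i-Pr2NEt (2.2 equiv), DMF/CH2Cl2, 0 °C to rt; chromatography
Reagents that add atoms: chloromethyl methyl ether (COCCl)
Why: Williamson-type O-alkylation of the symmetric triphenol with a limiting amount of the chloride should give the bis-ether as the main fraction of a statistical mixture, the mono- and tris-ethers being separated and recycled.

Step 2
Reactants: 2 3,5-bis(methoxymethoxy)phenol
Product: 3 2-bromo-3,5-bis(methoxymethoxy)phenol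
Conditions: NBS (1.0 equiv), i-Pr2NH (10 mol %), CH2Cl2, −78 °C
Reagents that add atoms: N-bromosuccinimide (O=C1CCC(=O)N1Br)
Why: Electrophilic aromatic bromination in which amine-mediated delivery of bromine through the hydrogen-bonded phenol should favour the two equivalent ortho carbons over the more hindered carbon between the two OMOM groups, the minor 4-bromo isomer being removed by chromatography.

Step 3
Reactants: 3 2-bromo-3,5-bis(methoxymethoxy)phenol
Product: 7 3,5-bis(methoxymethoxy)-2-(trimethylsilyl)phenyl trifluoromethanesulfonate, via silyl ether 4 (not isolated), via aryllithium 5 (not isolated), via lithium phenoxide 6 (not isolated)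
Conditions: HMDS, THF, 65 °C, evaporate; n-BuLi (1.1 equiv), THF, −100 to −78 °C; Tf2O (1.2 equiv), −78 to 0 °C
Reagents that add atoms: hexamethyldisilazane (C[Si](C)(C)N[Si](C)(C)C); trifluoromethanesulfonic anhydride (O=S(=O)(OS(=O)(=O)C(F)(F)F)C(F)(F)F)
Why: O-silylation, bromine–lithium exchange, anionic 1,3-silyl shift from oxygen to carbon (retro-Brook rearrangement) and triflation of the phenoxide form the standard one-flask route to ortho-silylaryl triflates, and aryl MOM ethers should tolerate it at low temperature.

Step 4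
Reactants: 8 5-bromo-2,4-dihydroxybenzaldehyde; 9 3-methylbut-2-enal
Product: 11 8-bromo-5-hydroxy-2,2-dimethyl-2H-chromene-6-carbaldehyde, via oxatriene 10 (not isolated)
Conditions: ethylenediammonium diacetate (10 mol %), xylene, 140 °C, removal of water
Reagents that add atoms: none
Why: Knoevenagel-type condensation at the only free carbon between the two phenol oxygens followed by oxa-6π electrocyclization should build ring D; the hydroxyl chelated to the formyl group stays free, so the ring closes on the other oxygen, and bromine blocks the alternative carbon.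

Step 5
Reactants: 11 8-bromo-5-hydroxy-2,2-dimethyl-2H-chromene-6-carbaldehyde
Product: 12 8-bromo-5-(methoxymethoxy)-2,2-dimethyl-2H-chromene-6-carbaldehyde
Conditions: MOMCl (1.5 equiv), i-Pr2NEt (2 equiv), CH2Cl2, 0 to 40 °C
Reagents that add atoms: chloromethyl methyl ether (COCCl)
Why: O-alkylation of the chelated phenol masks the ring B hydroxyl as the same acetal used on ring A, so that one final operation frees all three phenols.

Step 6
Reactants: 12 bromo aldehyde; 13 tributyl(3-methylbut-2-en-1-yl)stannane
Product: 14 5-(methoxymethoxy)-2,2-dimethyl-8-(3-methylbut-2-en-1-yl)-2H-chromene-6-carbaldehyde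
Conditions: Pd(PPh3)4 (5 mol %), DMF, 100 °C
Reagents that add atoms: none
Why: Stille cross-coupling (oxidative addition of zerovalent palladium into the aryl bromide, transmetalation of the allylic stannane at its α carbon, reductive elimination) should give the linear prenyl arene, and the aldehyde is not attacked by the stannane without a Lewis acid.

Step 7
Reactants: 14 prenylated aldehyde; 15 N-methoxy-N-methylacetamide
Product: 17 rac-β-hydroxy N-methoxy-N-methylamide, via lithium enolate 16 (not isolated)
Conditions: LiN(i-Pr)2 (1.2 equiv), THF, −78 °C; then 14; AcOH quench at −78 °C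
Reagents that add atoms: none
Why: Aldol addition of the lithium amide enolate to the aldehyde installs C3 and C4 at the amide oxidation level; the carbinol is left racemic on purpose because it is erased in step 8.

Step 8
Reactants: 17 rac-β-hydroxy amide
Product: 18 β-keto N-methoxy-N-methylamide
Conditions: Dess–Martin periodinane (1.3 equiv), CH2Cl2, 0 °C to rt
Reagents that add atoms: none
Why: Dess–Martin oxidation of the benzylic carbinol under non-basic conditions should avoid retro-aldol cleavage and leave the prenyl and chromene alkenes untouched.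

Step 9
Reactants: 18 β-keto amide
Product: 19 (3S)-β-hydroxy N-methoxy-N-methylamide
Conditions: RuCl[(S,S)-TsDPEN](p-cymene) (2 mol %), HCO2H/Et3N (5:2), DMF, 30 °C
Reagents that add atoms: none
Why: Noyori-type asymmetric transfer hydrogenation, in which outer-sphere hydride delivery from the ruthenium hydride of the (S,S) complex to the aryl ketone (aryl as the large group) should set the S carbinol, as known for aryl β-keto esters and amides; isolated alkenes are not reduced.

Step 10
Reactants: 19 (3S)-β-hydroxy amide
Product: 20 (3S)-β-(triethylsilyloxy) N-methoxy-N-methylamide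
Conditions: Et3SiCl (1.3 equiv), imidazole (2.5 equiv), DMF, 0 °C to rt
Reagents that add atoms: chlorotriethylsilane (CC[Si](Cl)(CC)CC)
Why: Imidazole-mediated silylation replaces the O–H by a fluoride-labile silyl group, so that step 11 can release the alkoxide in a medium free of proton sources.

Step 11
Reactants: 20 (3S)-β-(triethylsilyloxy) amide; 7 ortho-silylaryl triflate
Product: 25 (2S)-5,7-bis(methoxymethoxy)-2-[5-(methoxymethoxy)-2,2-dimethyl-8-(3-methylbut-2-en-1-yl)-2H-chromen-6-yl]-2,3-dihydro-4H-chromen-4-one, via cesium alkoxide 21 (not isolated), via aryne 22 (not isolated), via aryl cesium 23 (not isolated), via hemiaminal alkoxide 24 (not isolated)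
Conditions: CsF (5 equiv), 18-crown-6 (2 equiv), THF, 0 °C to rt, 7 (1.6 equiv) added over 3 h; then AcOH, −20 °C
Reagents that add atoms: none
Why: Proposed new method: fluoride strips the triethylsilyl group from 20 and unmasks aryne 22 from 7, the cesium alkoxide 21 adds to the aryne carbon remote from the flanking OMOM group (the inductively withdrawing C5 oxygen makes that carbon the electrophilic end and stabilises the carbanion on its neighbour, as in known additions to 3-alkoxyarynes), and aryl anion 23, which finds no proton source in the aprotic medium, attacks the amide carbonyl six atoms away to form the C4–C4a bond. The closest known reaction types are the fluoride-induced annulation of arynes with salicylates to xanthones (O-attack, then acylation by the aryl anion), the acyl-alkylation of 3,5-dialkoxyarynes with β-keto esters, and the Parham cyclization of aryllithiums onto amides. Ring C closes in a 6-exo-trig mode, and hemiaminal alkoxide 24 is held until the acetic acid quench, so that the base-labile flavanone never meets alkoxide or fluoride. No new stereocenter remains after collapse of 24, and C2 keeps the S configuration of 19 because its oxygen is arylated and the C2–O bond is never broken. The step needs O-regioselectivity on the aryne (secured by the polarisation through the C5 oxygen), acylation in preference to protonation of 23 (secured by the silyl ether in place of the free alcohol), and chemoselectivity over ene or [2+2] reactions of the prenyl and chromene alkenes (secured by slow addition of 7, which keeps the aryne dilute beside the far more nucleophilic alkoxide).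

Step 12
Reactants: 25 tris-MOM flavanone
Product: 26 target
Conditions: conc. HCl (5 equiv), MeOH/THF (4:1), 40 °C, monitored; NaHCO3 work-up
Reagents that add atoms: none
Why: Acid-catalysed transacetalisation of the three MOM ethers to dimethoxymethane should free the phenols; C2 is not α to the carbonyl, and the prenyl group has no free ortho hydroxyl to cyclise onto, so the configuration and the alkenes should survive a short, mild treatment.

**Compound list**

1 | phloroglucinol (benzene-1,3,5-triol) | Oc1cc(O)cc(O)c1 | starting material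
2 | 3,5-bis(methoxymethoxy)phenol | COCOc1cc(O)cc(OCOC)c1 | intermediate
3 | 2-bromo-3,5-bis(methoxymethoxy)phenol | COCOc1cc(O)c(Br)c(OCOC)c1 | intermediate
4 | [2-bromo-3,5-bis(methoxymethoxy)phenoxy]trimethylsilane | COCOc1cc(O[Si](C)(C)C)c(Br)c(OCOC)c1 | intermediate
5 | [2,4-bis(methoxymethoxy)-6-(trimethylsilyloxy)phenyl]lithium | COCOc1cc(O[Si](C)(C)C)c([Li])c(OCOC)c1 | intermediate
6 | lithium 3,5-bis(methoxymethoxy)-2-(trimethylsilyl)phenoxide | COCOc1cc([O-])c([Si](C)(C)C)c(OCOC)c1.[Li+] | intermediate
7 | 3,5-bis(methoxymethoxy)-2-(trimethylsilyl)phenyl trifluoromethanesulfonate | COCOc1cc(OS(=O)(=O)C(F)(F)F)c([Si](C)(C)C)c(OCOC)c1 | intermediate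
8 | 5-bromo-2,4-dihydroxybenzaldehyde | O=Cc1cc(Br)c(O)cc1O | starting material
9 | 3-methylbut-2-enal | CC(C)=CC=O | starting material
10 | 3-bromo-6-hydroxy-5-(3-methylbut-2-en-1-ylidene)-4-oxocyclohexa-1,6-diene-1-carbaldehyde (oxatriene) | O=CC1=C(O)C(=CC=C(C)C)C(=O)C(Br)=C1 | intermediate
11 | 8-bromo-5-hydroxy-2,2-dimethyl-2H-chromene-6-carbaldehyde | CC1(C)C=Cc2c(O)c(C=O)cc(Br)c2O1 | intermediate
12 | 8-bromo-5-(methoxymethoxy)-2,2-dimethyl-2H-chromene-6-carbaldehyde | CC1(C)C=Cc2c(OCOC)c(C=O)cc(Br)c2O1 | intermediate
13 | tributyl(3-methylbut-2-en-1-yl)stannane | CCCC[Sn](CCCC)(CCCC)CC=C(C)C | starting material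
14 | 5-(methoxymethoxy)-2,2-dimethyl-8-(3-methylbut-2-en-1-yl)-2H-chromene-6-carbaldehyde | CC(C)=CCc1cc(C=O)c(OCOC)c2c1OC(C)(C)C=C2 | intermediate
15 | N-methoxy-N-methylacetamide | CC(=O)N(C)OC | starting material
16 | lithium 1-[methoxy(methyl)amino]ethen-1-olate | C=C([O-])N(C)OC.[Li+] | intermediate
17 | rac-3-hydroxy-N-methoxy-3-[5-(methoxymethoxy)-2,2-dimethyl-8-(3-methylbut-2-en-1-yl)-2H-chromen-6-yl]-N-methylpropanamide | CC(C)=CCc1cc(C(O)CC(=O)N(C)OC)c(OCOC)c2c1OC(C)(C)C=C2 | intermediate
18 | N-methoxy-3-[5-(methoxymethoxy)-2,2-dimethyl-8-(3-methylbut-2-en-1-yl)-2H-chromen-6-yl]-N-methyl-3-oxopropanamide | CC(C)=CCc1cc(C(=O)CC(=O)N(C)OC)c(OCOC)c2c1OC(C)(C)C=C2 | intermediate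
19 | (3S)-3-hydroxy-N-methoxy-3-[5-(methoxymethoxy)-2,2-dimethyl-8-(3-methylbut-2-en-1-yl)-2H-chromen-6-yl]-N-methylpropanamide | CC(C)=CCc1cc([C@@H](O)CC(=O)N(C)OC)c(OCOC)c2c1OC(C)(C)C=C2 | intermediate
20 | (3S)-N-methoxy-3-[5-(methoxymethoxy)-2,2-dimethyl-8-(3-methylbut-2-en-1-yl)-2H-chromen-6-yl]-N-methyl-3-(triethylsilyloxy)propanamide | CC(C)=CCc1cc([C@@H](O[Si](CC)(CC)CC)CC(=O)N(C)OC)c(OCOC)c2c1OC(C)(C)C=C2 | intermediate
21 | cesium (1S)-3-[methoxy(methyl)amino]-1-[5-(methoxymethoxy)-2,2-dimethyl-8-(3-methylbut-2-en-1-yl)-2H-chromen-6-yl]-3-oxopropan-1-olate | CC(C)=CCc1cc([C@@H]([O-])CC(=O)N(C)OC)c(OCOC)c2c1OC(C)(C)C=C2.[Cs+] | intermediate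
22 | 3,5-bis(methoxymethoxy)benzyne (1,2-didehydro-3,5-bis(methoxymethoxy)benzene) | COCOC1=CC(OCOC)=CC#C1 | intermediate
23 | cesium 2-aryloxy-4,6-bis(methoxymethoxy)phenide, the aryloxy group being the (1S)-3-[methoxy(methyl)amino]-3-oxo-1-(chromen-6-yl)propoxy unit of 21 | CC(C)=CCc1cc([C@@H](Oc3cc(OCOC)cc(OCOC)[c-]3)CC(=O)N(C)OC)c(OCOC)c2c1OC(C)(C)C=C2.[Cs+] | intermediate
24 | cesium (2S)-4-[methoxy(methyl)amino]-5,7-bis(methoxymethoxy)-2-[5-(methoxymethoxy)-2,2-dimethyl-8-(3-methylbut-2-en-1-yl)-2H-chromen-6-yl]chroman-4-olate | CC(C)=CCc1cc([C@@H]3CC([O-])(N(C)OC)c4c(OCOC)cc(OCOC)cc4O3)c(OCOC)c2c1OC(C)(C)C=C2.[Cs+] | intermediate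
25 | (2S)-5,7-bis(methoxymethoxy)-2-[5-(methoxymethoxy)-2,2-dimethyl-8-(3-methylbut-2-en-1-yl)-2H-chromen-6-yl]-2,3-dihydro-4H-chromen-4-one | CC(C)=CCc1cc([C@@H]3CC(=O)c4c(OCOC)cc(OCOC)cc4O3)c(OCOC)c2c1OC(C)(C)C=C2 | intermediate
26 | (2S)-5,7-dihydroxy-2-[5-hydroxy-2,2-dimethyl-8-(3-methylbut-2-en-1-yl)-2H-chromen-6-yl]-2,3-dihydro-4H-chromen-4-one | CC(C)=CCc1cc([C@@H]2CC(=O)c3c(O)cc(O)cc3O2)c(O)c2c1OC(C)(C)C=C2 | target

**Count and risks**

Total steps: 12. Longest linear sequence: 9 (steps 4 to 12); steps 1 to 3 form the convergent ring A branch.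

Steps most likely to fail:

1. Step 11 (Proposed new method). The aryl anion may be protonated before it reaches the amide, the free alkoxide may undergo retro-aldol cleavage, or the hemiaminal may collapse early and expose the flavanone to base (ring opening, loss of configuration). Fallback by known chemistry, setting out from keto amide 18 and returning at 25: transfer hydrogenation with the antipodal catalyst RuCl[(R,R)-TsDPEN](p-cymene) in HCO2H/Et3N should give the antipodal alcohol (3R)-3-hydroxy-N-methoxy-3-[5-(methoxymethoxy)-2,2-dimethyl-8-(3-methylbut-2-en-1-yl)-2H-chromen-6-yl]-N-methylpropanamide F1. Mitsunobu etherification of it with bromophenol 3 (PPh3, DIAD, toluene, 0 °C) should give, with inversion, the aryl ether (3S)-3-[2-bromo-3,5-bis(methoxymethoxy)phenoxy]-N-methoxy-3-[5-(methoxymethoxy)-2,2-dimethyl-8-(3-methylbut-2-en-1-yl)-2H-chromen-6-yl]-N-methylpropanamide F2. Bromine–lithium exchange (t-BuLi, 2.1 equiv, THF, −100 °C) should give the aryllithium of that ether F3, which closes ring C by Parham cyclization to the lithium hemiaminal alkoxide F4. An AcOH quench then gives 25.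

2. Step 12. Acid may ionise the benzylic C2–O1 bond, which is activated by the two oxygens on ring B (erosion of configuration), or add HCl or methanol across the prenyl alkene. Fallback, setting out from 25 and returning at 26: TMSOTf (6 equiv) and 2,2'-bipyridyl (9 equiv) in CH2Cl2 at 0 °C should exchange the three aryl MOM groups for silyl groups without free protic acid, giving the target's tris(trimethylsilyl) ether F5. Stirring it in THF/water at rt should hydrolyse it to 26.

3. Step 2. Bromination may go to the carbon between the two OMOM groups or run on to the dibromide. Fallback, setting out from 2 and returning at 7, with the silyl group placed by directed ortho-metalation instead of halogenation: Et2NCOCl and K2CO3 in MeCN should give 3,5-bis(methoxymethoxy)phenyl diethylcarbamate F6. s-BuLi/TMEDA in THF at −78 °C followed by Me3SiCl should silylate the carbon between the carbamate (the stronger director) and an OMOM group, giving 3,5-bis(methoxymethoxy)-2-(trimethylsilyl)phenyl diethylcarbamate F7. LiAlH4 in THF at 0 °C should cleave the carbamate to 3,5-bis(methoxymethoxy)-2-(trimethylsilyl)phenol F8, and Tf2O/pyridine in CH2Cl2 at 0 °C should give 7.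

Further compounds
F1 | step 11 | (3R)-3-hydroxy-N-methoxy-3-[5-(methoxymethoxy)-2,2-dimethyl-8-(3-methylbut-2-en-1-yl)-2H-chromen-6-yl]-N-methylpropanamide | CC(C)=CCc1cc([C@H](O)CC(=O)N(C)OC)c(OCOC)c2c1OC(C)(C)C=C2
F2 | step 11 | (3S)-3-[2-bromo-3,5-bis(methoxymethoxy)phenoxy]-N-methoxy-3-[5-(methoxymethoxy)-2,2-dimethyl-8-(3-methylbut-2-en-1-yl)-2H-chromen-6-yl]-N-methylpropanamide | CC(C)=CCc1cc([C@@H](Oc3cc(OCOC)cc(OCOC)c3Br)CC(=O)N(C)OC)c(OCOC)c2c1OC(C)(C)C=C2
F3 | step 11 | aryllithium from bromine–lithium exchange of F2 | CC(C)=CCc1cc([C@@H](Oc3cc(OCOC)cc(OCOC)c3[Li])CC(=O)N(C)OC)c(OCOC)c2c1OC(C)(C)C=C2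
F4 | step 11 | lithium (2S)-4-[methoxy(methyl)amino]-5,7-bis(methoxymethoxy)-2-[5-(methoxymethoxy)-2,2-dimethyl-8-(3-methylbut-2-en-1-yl)-2H-chromen-6-yl]chroman-4-olate | CC(C)=CCc1cc([C@@H]3CC([O-])(N(C)OC)c4c(OCOC)cc(OCOC)cc4O3)c(OCOC)c2c1OC(C)(C)C=C2.[Li+]
F5 | step 12 | (2S)-2-[2,2-dimethyl-8-(3-methylbut-2-en-1-yl)-5-(trimethylsilyloxy)-2H-chromen-6-yl]-5,7-bis(trimethylsilyloxy)-2,3-dihydro-4H-chromen-4-one | CC(C)=CCc1cc([C@@H]2CC(=O)c3c(O[Si](C)(C)C)cc(O[Si](C)(C)C)cc3O2)c(O[Si](C)(C)C)c2c1OC(C)(C)C=C2
F6 | step 2 | 3,5-bis(methoxymethoxy)phenyl diethylcarbamate | CCN(CC)C(=O)Oc1cc(OCOC)cc(OCOC)c1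
F7 | step 2 | 3,5-bis(methoxymethoxy)-2-(trimethylsilyl)phenyl diethylcarbamate | CCN(CC)C(=O)Oc1cc(OCOC)cc(OCOC)c1[Si](C)(C)C
F8 | step 2 | 3,5-bis(methoxymethoxy)-2-(trimethylsilyl)phenol | COCOc1cc(O)c([Si](C)(C)C)c(OCOC)c1
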